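If impurity takes catalyst one for one, the slope of the target line is a working loading times a turnover, and with that rule I draw spring and dawn.

| flask | substrate | gas | free catalyst | impurity | remark | time |
|---|---|---|---|---|---|---|
| delta | 0.17 M (fed, over 6.0 min) | 36 mM (held) | 0.2 mol% | 52 µM | run made earlier; the fed solution adds 0.25 times the starting volume |  |
| beta | 0.25 M (fed, over 6.0 min) | 36 mM (held) | 0.4 mol% | 52 µM | run made earlier; the fed solution adds 0.25 times the starting volume |  |
| spring | 0.25 M (fed, over 6.0 min) | 36 mM (held) | 0.2 mol% | 52 µM | the fed solution adds 0.25 times the starting volume | 8.0 min |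
| dawn | 0.25 M | 36 mM | 0.2 mol% | 150 µM | everything together at the start, the whole solution of substrate included, so that from the start the volume is larger by 0.25 times the starting volume | 2.0 min |

| run | time / min | target / % | substrate / % |
|---|---|---|---|
| delta | 1.00 | 4.2 | 13.1 |
| delta | 2.00 | 6.8 | 25.3 |
| delta | 3.00 | 12.9 | 36.2 |
| delta | 4.00 | 16.6 | 47.2 |
| delta | 5.00 | 24.5 | 59.0 |
| beta | 0.417 | 0.8 | 5.7 |
| beta | 0.667 | 3.4 | 7.8 |
| beta | 1.33 | 7.9 | 11.8 |
| beta | 2.50 | 20.2 | 20.3 |
| beta | 5.00 | 47.3 | 35.9 |

(readings scatter by 1 percentage point)

- charges are per starting volume, the dose included; the dosed solution carries all of it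
- the numbers in the tables scatter with a standard deviation of 1 percentage point
- percentages count the whole charge, also what has not yet gone in
- no earlier run changes the charge of impurity; that part of a forecast is a guess

- which of the two ends with the higher amount of target, in percent of the substrate charged ("neither" if they lie within 2 percentage points) (spring / dawn / neither)
- target at the end, in percent of the substrate charged, spring
- target at the end, in percent of the substrate charged, dawn

In spring the free catalyst charged less the impurity, both as fractions of the substrate charged, comes to 0.179%, the working loading. That one-for-one step is a guess, as no run changes the impurity.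

Beta has spring's substrate charge, so its percentages carry over, and its working loading is 0.379%. Its slopes give a turnover of

17.9 min⁻¹ with substrate near 9.80%,
28.6 min⁻¹ with substrate near 28.1%.

So in beta's readings turnover grows with substrate, as a power of about 0.444. In delta, target and substrate at the last reading add up to 83.5%, and 83.3% had gone in, so what is fed and not yet target is substrate.

Spring's line starts at zero while the feed brings in the charge at 0.167 min⁻¹. A first pass at beta's later turnover gives

slope 0.0512 min⁻¹, so substrate 69.3% at the knee, the end of the feed at 6.0 min.

Putting that substrate back in gives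

turnover 42.7 min⁻¹, slope 0.0765 min⁻¹,
target 31.8% at the knee, 47.1% at 8.0 min.

On my line target crosses substrate at 8.38 min, and the level ahead is the whole charge.

Dawn has a working loading of 0.140% and starts with the whole substrate in, so its slope is 0.0704 min⁻¹, which gives 14.1%.

My figures put spring higher than dawn. The forecast also picks spring, but it stands below my figures, with 45% for spring and 10.5% for dawn: “Spring ends clearly higher.”

The flask gives 52.1% for spring and 14.2% for dawn.

    substrate + free catalyst → catalyst intermediate A (k = 55.0 M⁻¹ s⁻¹)
    gas ⇌ partner, rate k2*(csat - [partner]) (kL = 0.0230 s⁻¹)
    catalyst intermediate B → free catalyst + target (k = 7.10 s⁻¹)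
    free catalyst + impurity → spent catalyst (k = 6400 M⁻¹ s⁻¹)
    partner + catalyst intermediate A ⇌ catalyst intermediate B (K = 9.50 M⁻¹, k = 3500 M⁻¹ s⁻¹)
    free catalyst ⇌ dormant form (K = 2.80, k = 0.0140 s⁻¹)

In spring 10.4% of the catalyst is spent, and the working loading took off 10.4%. At 8.00 min in spring, substrate's half-life by its step with free catalyst is 4.4 min, ten times the 0.42 min reckoned with the whole catalyst charge free, while free catalyst stands at 11.9%, catalyst intermediate A (the resting state of the round) at 37.9%, catalyst intermediate B at 8.81% and dormant form at 31.0%.

The neighbour of spring with 1.3 × 10⁻⁴ M of impurity has a working loading of 0.148%, so scaling spring's result by 0.827 gives 43.1%. The flask gives 45.3%.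

The readings were computed with made-up constants; noise was put on by code.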